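**Retrosynthetic overview**

1. Locants and rings: ring A = C4(H, isopropyl)–C5H2–C6H–C7H–C13; ring B = C6–C7–C13–C14H2–C15H(OH); A and B share C6–C7–C13 (norbornane, C7 = one-carbon bridge, C13 quaternary; exo = on the side of C7); ring C = C7–C8H–C9(CH3)–C11H2–C12H2–C13; ring D = C8–C9–C17H(Br)–C18H2–C19H2–C20(OH)(CH3); β = the face of the C9 methyl.
2. Target ⇐ C15 ketone (hydride from the endo face) ⇐ exo-isopropenyl ⇐ C4–CO2H (decarboxylative exo vinylation; the carboxyl is only an activating group and is removed).
3. Ring A, the last ring ⇐ double Michael addition (formal [4+2]) of tricyclic cyclopentenone 18 (rings B, C, D) with allyl acrylate: bond C6–C5 first, then C4–C13. Enabling feature: with C15 as ketone and C13=C14 unsaturated, ring B is a cyclopentenone whose α′-carbon C6 (nucleophilic) and β-carbon C13 (electrophilic) flank C7, so the C5–C4 bridge of ring A is an acrylate unit.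
4. Ring B ⇐ aldol condensation of the C13 ketone with an acetonyl group on C7. Ring D: C20 carbinol from a C8=C20 alkene (hydroboration, oxidation, MeMgBr); C17–Br from a vinyl bromide by hydrogen-atom-transfer hydrogenation.
5. Rings C and D ⇐ (S)-Wieland–Miescher ketone 1. Order of ring formation: C and D (purchased), B (step 14), A (step 15).

Key step: step 15

Remark: 1, 4, 19 and 23 are taken as commercial; 7–16 are drawn as the C7 epimer with the side chain on the α-face, and any C7 epimer carried along should converge in step 14, where C7 is α to the C13 ketone.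

**Route**

Step 1
Reactants: 1 (S)-Wieland–Miescher ketone
Product: 2 (4aS,5S)-5-hydroxy-4a-methyl-4,4a,5,6,7,8-hexahydronaphthalen-2(3H)-one (17β-OH)
Conditions: NaBH4 (0.3 equiv), EtOH, −10 °C
Reagents that add atoms: none
Why: Chemoselective borohydride reduction of the saturated ketone; axial hydride attack from the face opposite the angular methyl should give the equatorial 17β-alcohol.

Step 2
Reactants: 2 hydroxy enone
Product: 3 TBDPS ether of 2
Conditions: TBDPSCl, imidazole, DMAP (cat.), DMF, 50 °C
Reagents that add atoms: tert-butyl(chloro)diphenylsilane, CC(C)(C)[Si](Cl)(c1ccccc1)c1ccccc1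
Why: Silyl ether formation; TBDPS is chosen because it should survive the acidic ketalisation, the base and the hydride steps.

Step 3
Reactants: 3 TBDPS ether; 4 3-bromo-2-methylprop-1-ene
Product: 5 C7-(2-methylallyl) enone
Conditions: KOtBu (1.05 equiv), tBuOH/THF, 0 °C to rt; then 4, 0 °C; dilute HCl work-up
Reagents that add atoms: none
Why: α-Alkylation of the extended (thermodynamic) dienolate: γ-deprotonation at C20, C-alkylation at C7 by the allylic bromide and reconjugation should give the tetrasubstituted enone; no stereocentre is formed.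

Step 4
Reactants: 5 methallyl enone
Product: 6 enone methyl ketone (2-oxopropyl on C7)
Conditions: OsO4 (2 mol %), NaIO4, 2,6-lutidine, dioxane/H2O, rt
Reagents that add atoms: sodium periodate, [Na+].[O-]I(=O)(=O)=O
Why: Lemieux–Johnson oxidative cleavage; the electron-rich 1,1-disubstituted alkene should be dihydroxylated and cleaved while the electron-poor tetrasubstituted enone double bond stays.

Step 5
Reactants: 6 enone methyl ketone
Product: 7 bis(ethylene ketal) with the double bond at C8=C20
Conditions: ethylene glycol, TsOH·H2O (cat.), benzene, reflux, Dean–Stark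
Reagents that add atoms: ethylene glycol, OCCO
Why: Acid-catalysed ketalisation of both ketones; the enone-derived ketal should form with migration of the double bond to C8=C20, which exposes C20, while C7 becomes an sp3 centre of inconsequential configuration.

Step 6
Reactants: 7 bis-ketal alkene
Product: 9 secondary alcohol (20α-OH; 8α-H; trans-decalin), via alkylborane 8 (not isolated)
Conditions: BH3·THF, THF, 0 °C to rt; then NaOH, H2O2, 0 °C to rt
Reagents that add atoms: borane (boron only in 8), B; hydrogen peroxide, OO
Why: Hydroboration–oxidation: syn addition from the α-face, opposite the axial C9 methyl, should put boron on the less substituted C20 and hydrogen on C8, setting the trans ring fusion (8α-H).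

Step 7
Reactants: 9 secondary alcohol
Product: 10 C20 ketone
Conditions: Dess–Martin periodinane, NaHCO3, CH2Cl2, rt
Reagents that add atoms: none
Why: Dess–Martin oxidation; the trans-fused C8 centre next to the new ketone is the thermodynamically preferred epimer and should be kept.

Step 8
Reactants: 10 C20 ketone
Product: 11 tertiary alcohol (20β-OH axial; 20α-CH3)
Conditions: MeMgBr, CeCl3, THF, −78 to 0 °C
Reagents that add atoms: methylmagnesium bromide, C[Mg]Br
Why: Grignard addition; the axial trajectory is blocked by the 1,3-diaxial C9 methyl, so methyl should enter equatorially from the α-face and leave the hydroxyl axial on the β-face.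

Step 9
Reactants: 11 tertiary alcohol
Product: 12 17β,20β-diol
Conditions: TBAF, THF, 50 °C
Reagents that add atoms: none
Why: Fluoride-induced cleavage of the silyl ether.

Step 10
Reactants: 12 diol
Product: 13 C17 ketone
Conditions: Dess–Martin periodinane, NaHCO3, CH2Cl2, rt
Reagents that add atoms: none
Why: Dess–Martin oxidation of the only secondary alcohol; the tertiary C20 hydroxyl cannot be oxidised.

Step 11
Reactants: 13 C17 ketone
Product: 14 C17 hydrazone
Conditions: N2H4·H2O (excess), Et3N, EtOH, reflux
Reagents that add atoms: hydrazine (as hydrate), NN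
Why: Hydrazone formation at the only free carbonyl group, the other two being ketals.

Step 12
Reactants: 14 hydrazone
Product: 15 vinyl bromide (17-bromo, C17=C18)
Conditions: NBS (2.2 equiv), pyridine, 0 °C
Reagents that add atoms: N-bromosuccinimide, O=C1CCC(=O)N1Br
Why: Barton-type vinyl halide synthesis: bromination of the hydrazone, loss of N2 and loss of a C18 proton should give the alkenyl bromide, C9 being quaternary so that only one regioisomer can form.

Step 13
Reactants: 15 vinyl bromide
Product: 16 17β-bromide (equatorial Br; 17α-H)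
Conditions: Mn(dpm)3 (10 mol %), PhSiH3, TBHP, iPrOH, rt
Reagents that add atoms: none
Why: Metal-hydride hydrogen-atom-transfer hydrogenation, a reaction type that reduces haloalkenes to alkyl halides: H· should add to C18, and the α-bromo radical at C17 should take its hydrogen axially from the α-face, anti to the axial C9 methyl, leaving bromine equatorial.

Step 14
Reactants: 16 bromo bis-ketal
Product: 18 tricyclic enone (rings B, C, D), via diketone 17 (not isolated)
Conditions: 2 M HCl, THF, rt; then KOH, MeOH, 50 °C
Reagents that add atoms: water, O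
Why: Ketal hydrolysis, then intramolecular aldol condensation of the methyl ketone (C14) onto the C13 ketone should close the five-membered ring B as the C13=C14 enone, with C7 equilibrating to the equatorial side chain (7β-H).

Step 15
Reactants: 18 tricyclic enone; 19 allyl acrylate
Product: 21 tetracyclic keto allyl ester (ring A closed; C15 ketone; ester on C4), via lithium ester enolate 20 (not isolated)
Conditions: LDA (2.2 equiv), THF, −78 °C; 19 (1.1 equiv), −78 to 0 °C; aq. NH4Cl
Reagents that add atoms: none
Why: LDA deprotonates the tertiary alcohol and then, kinetically, the α′-carbon C6 of the cyclopentenone; the cross-conjugated dienolate adds to allyl acrylate (C6–C5 bond) to give ester enolate 20, which attacks the enone β-carbon C13 (C4–C13 bond) and leaves the C15 ketone enolate for protonation. The closest known reaction type is the aprotic double Michael addition (anionic formal [4+2] annulation) of cross-conjugated cycloalkenone enolates with acrylates, which in intramolecular cases converts cyclopentenones into bicyclo[2.2.1]heptan-2-ones. Ring A is closed by the second bond in a 5-exo-trig Michael ring closure, rings B, C and D being present already, and this closure also creates the quaternary centre C13. C6 is under substrate control, the acrylate approaching the dienolate face opposite to C8 on the neighbouring C7; C13 is then fixed by the two-carbon tether, which can only reach the same face; C4 should form as an epimer mixture (endo ester drawn) and is reset in step 17. The step needs enolisation at C6 and not at the γ-positions C7 and C12, which LDA at −78 °C should secure, and it needs the ring closure to outrun acrylate oligomerisation, which intramolecularity and the gain from ester enolate to ketone enolate favour. The equatorial, neopentyl-type C17 bromide and the C20 lithium alkoxide should be spectators.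

Step 16
Reactants: 21 keto allyl ester
Product: 22 keto acid
Conditions: Pd(PPh3)4 (5 mol %), morpholine, THF, rt
Reagents that add atoms: none
Why: Tsuji–Trost-type deallylation by zerovalent palladium with morpholine as allyl acceptor; the neutral conditions should avoid retro-Michael opening of the strained keto ester and leave the alkyl bromide untouched.

Step 17
Reactants: 22 keto acid; 23 2-bromopropene
Product: 24 exo-isopropenyl ketone (4-H endo)
Conditions: Ir[dF(CF3)ppy]2(dtbbpy)PF6 (1 mol %), NiCl2·glyme (10 mol %), 4,4′-di-tert-butyl-2,2′-bipyridine, DBU, 23 (5 equiv), DMSO, blue LEDs, rt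
Reagents that add atoms: none
Why: Photoredox/nickel decarboxylative vinylation: the carboxylate is oxidised and loses CO2, and the secondary 2-norbornyl-type C4 radical should be captured by the vinylnickel species on the exo face (the endo face lies under the C14–C15 bridge, the syn position on C7 carries only H), so C4 is set with exo-isopropenyl and endo-H whatever its configuration in 22.

Step 18
Reactants: 24 isopropenyl ketone
Product: 25 exo-isopropyl ketone
Conditions: H2 (1 atm), RhCl(PPh3)3 (5 mol %), benzene, rt
Reagents that add atoms: none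
Why: Homogeneous catalytic hydrogenation of the 1,1-disubstituted alkene; no stereocentre is formed, and ketone and alkyl bromide should be tolerated.

Step 19
Reactants: 25 isopropyl ketone
Product: 26 target CNP0317598.2
Conditions: NaBH4, MeOH, 0 °C
Reagents that add atoms: none
Why: Borohydride reduction; the exo face of C15 is covered by C8 (syn substituent on the C7 bridge) and ring D, so hydride should arrive from the endo face and give the exo alcohol (isoborneol-type selectivity).

**Compound list**

1 | (S)-Wieland–Miescher ketone, (8aS)-8a-methyl-3,4,8,8a-tetrahydronaphthalene-1,6(2H,7H)-dione | C[C@]12CCC(=O)C=C1CCCC2=O | starting material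
2 | (4aS,5S)-5-hydroxy-4a-methyl-4,4a,5,6,7,8-hexahydronaphthalen-2(3H)-one (17β-OH, cis to the angular methyl) | C[C@]12CCC(=O)C=C1CCC[C@@H]2O | intermediate
3 | (4aS,5S)-5-[(tert-butyldiphenylsilyl)oxy]-4a-methyl-4,4a,5,6,7,8-hexahydronaphthalen-2(3H)-one | C[C@]12CCC(=O)C=C1CCC[C@@H]2O[Si](c1ccccc1)(c1ccccc1)C(C)(C)C | intermediate
4 | 3-bromo-2-methylprop-1-ene | C=C(C)CBr | starting material
5 | (4aS,5S)-5-[(tert-butyldiphenylsilyl)oxy]-4a-methyl-1-(2-methylprop-2-en-1-yl)-4,4a,5,6,7,8-hexahydronaphthalen-2(3H)-one (methallyl on C7) | C[C@]12CCC(=O)C(CC(C)=C)=C1CCC[C@@H]2O[Si](c1ccccc1)(c1ccccc1)C(C)(C)C | intermediate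
6 | (4aS,5S)-5-[(tert-butyldiphenylsilyl)oxy]-4a-methyl-1-(2-oxopropyl)-4,4a,5,6,7,8-hexahydronaphthalen-2(3H)-one | C[C@]12CCC(=O)C(CC(C)=O)=C1CCC[C@@H]2O[Si](c1ccccc1)(c1ccccc1)C(C)(C)C | intermediate
7 | bis(ethylene ketal) of 6 with the ring double bond at C8=C20: spiro-1,3-dioxolane at C13, (2-methyl-1,3-dioxolan-2-yl)methyl on C7 (7β-H), 9β-CH3, 17β-OTBDPS | C[C@]12CCC3(OCCO3)[C@@H](CC4(C)OCCO4)C1=CCC[C@@H]2O[Si](c1ccccc1)(c1ccccc1)C(C)(C)C | intermediate
8 | alkylborane from 7: 20α-BH2, 8α-H | C[C@]12CCC3(OCCO3)[C@@H](CC4(C)OCCO4)[C@@H]1[C@@H](B)CC[C@@H]2O[Si](c1ccccc1)(c1ccccc1)C(C)(C)C | intermediate (not isolated)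
9 | secondary alcohol: 20α-OH (equatorial), 8α-H, trans-decalin, otherwise as 7 | C[C@]12CCC3(OCCO3)[C@@H](CC4(C)OCCO4)[C@@H]1[C@@H](O)CC[C@@H]2O[Si](c1ccccc1)(c1ccccc1)C(C)(C)C | intermediate
10 | C20 ketone of 9 | C[C@]12CCC3(OCCO3)[C@@H](CC4(C)OCCO4)[C@@H]1C(=O)CC[C@@H]2O[Si](c1ccccc1)(c1ccccc1)C(C)(C)C | intermediate
11 | tertiary alcohol: 20β-OH (axial), 20α-CH3, otherwise as 10 | C[C@]12CCC3(OCCO3)[C@@H](CC4(C)OCCO4)[C@@H]1[C@](C)(O)CC[C@@H]2O[Si](c1ccccc1)(c1ccccc1)C(C)(C)C | intermediate
12 | 17β,20β-diol (silyl group removed) | C[C@]12CCC3(OCCO3)[C@@H](CC4(C)OCCO4)[C@@H]1[C@](C)(O)CC[C@@H]2O | intermediate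
13 | C17 ketone of 12 | C[C@]12CCC3(OCCO3)[C@@H](CC4(C)OCCO4)[C@@H]1[C@](C)(O)CCC2=O | intermediate
14 | C17 hydrazone of 13 | C[C@]12CCC3(OCCO3)[C@@H](CC4(C)OCCO4)[C@@H]1[C@](C)(O)CCC2=NN | intermediate
15 | vinyl bromide: 17-bromo, C17=C18 double bond | C[C@]12CCC3(OCCO3)[C@@H](CC4(C)OCCO4)[C@@H]1[C@](C)(O)CC=C2Br | intermediate
16 | 17β-bromide (equatorial Br, 17α-H), ring D saturated | C[C@]12CCC3(OCCO3)[C@@H](CC4(C)OCCO4)[C@@H]1[C@](C)(O)CC[C@@H]2Br | intermediate
17 | diketone: C13 ketone, 2-oxopropyl on C7 (7β-H), 8α-H, 9β-CH3, 17β-Br, 20β-OH, 20α-CH3 | C[C@]12CCC(=O)[C@@H](CC(C)=O)[C@@H]1[C@](C)(O)CC[C@@H]2Br | intermediate (not isolated)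
18 | tricyclic enone: 6-bromo-9-hydroxy-5a,9-dimethyl-1,4,5,5a,6,7,8,9,9a,9b-decahydro-2H-cyclopenta[a]naphthalen-2-one; in the locants used here C13=C14, C15=O, C6H2, 7β-H, 8α-H, 9β-CH3, 17β-Br, 20β-OH | C[C@]12CCC3=CC(=O)C[C@H]3[C@@H]1[C@](C)(O)CC[C@@H]2Br | intermediate
19 | allyl acrylate (prop-2-en-1-yl prop-2-enoate) | C=CC(=O)OCC=C | starting material
20 | lithium enolate of the allyl ester after the first Michael addition: C6–C5 bond formed trans to C8, cyclopentenone intact, C20 lithium alkoxide | [Li]OC(OCC=C)=CC[C@@H]1[C@H]2[C@H]3[C@](C)(CCC2=CC1=O)[C@@H](Br)CC[C@@]3(C)O[Li] | intermediate (not isolated)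
21 | tetracyclic keto ester: skeleton of the target with C15 ketone and CO2CH2CH=CH2 on C4 in place of isopropyl (endo epimer drawn) | C=CCOC(=O)[C@H]1C[C@@H]2[C@H]3[C@H]4[C@](C)(CC[C@@]31CC2=O)[C@@H](Br)CC[C@@]4(C)O | intermediate
22 | keto acid: as 21 with CO2H on C4 | OC(=O)[C@H]1C[C@@H]2[C@H]3[C@H]4[C@](C)(CC[C@@]31CC2=O)[C@@H](Br)CC[C@@]4(C)O | intermediate
23 | 2-bromopropene | C=C(C)Br | starting material
24 | exo-isopropenyl ketone: prop-1-en-2-yl exo on C4, 4-H endo, C15 ketone | C=C(C)[C@@H]1C[C@@H]2[C@H]3[C@H]4[C@](C)(CC[C@@]31CC2=O)[C@@H](Br)CC[C@@]4(C)O | intermediate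
25 | exo-isopropyl ketone (15-ketone of the target) | CC(C)[C@@H]1C[C@@H]2[C@H]3[C@H]4[C@](C)(CC[C@@]31CC2=O)[C@@H](Br)CC[C@@]4(C)O | intermediate
26 | CNP0317598.2: 4-exo-isopropyl, 15-exo-OH, 17β-Br, 20β-OH, 20α-CH3, 9β-CH3 | CC(C)[C@@H]1C[C@@H]2[C@H]3[C@H]4[C@](C)(CC[C@@]31C[C@H]2O)[C@@H](Br)CC[C@@]4(C)O | target

**Step count**

Total: 19 steps. Longest linear sequence: 19 steps (1 to 26).

**Steps most likely to fail, with fallbacks**

Step 15. The ring-closing second conjugate addition builds a strained bicycle and a quaternary centre. It may be slower than proton transfer or acrylate oligomerisation, so the sequence may stop after the first Michael addition or reopen on warming. The fallback sets out from 18 and replaces the anionic sequence by a cycloaddition of a neutral diene. Kinetic enolisation (LDA, then TBSCl, THF, −78 °C) should give the 2-silyloxy cyclopentadiene F1. A Diels–Alder reaction with allyl acrylate 19, promoted by Me2AlCl in CH2Cl2 at −78 °C (cold enough to suppress 1,5-hydrogen shifts of the diene), should give the silyl enol ether cycloadduct F2. Dilute HCl in THF then cleaves the enol ether, and the route is rejoined at 21.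

Step 17. Single-electron oxidation of a non-activated secondary carboxylate is slow, and capture of the hindered C4 radical by nickel may lose out to hydrogen abstraction (protodecarboxylation). The fallback sets out from 22. N-Hydroxyphthalimide and N,N′-diisopropylcarbodiimide (DMAP, CH2Cl2) should give the redox-active ester F3. This is coupled thermally with isopropenylzinc chloride (from isopropenylmagnesium bromide and ZnCl2) under NiCl2·glyme and 2,2′-bipyridine in THF/DMF; the radical is again captured on the exo face, and the route is rejoined at 24.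

Step 13. The first hydrogen atom may add to the bromine-bearing carbon, after which β-scission expels bromine; the facial selectivity of the second hydrogen transfer may also be insufficient. The fallback sets out from hydrazone 14 and avoids the alkene. Oxidation with CuBr2 and LiOtBu in THF should give the geminal dibromide F4. Monoreduction with Bu3SnH (1.0 equiv, Et3B/air, toluene, −78 °C) should deliver hydrogen axially to the α-bromo radical from the face opposite the C9 methyl, and the route is rejoined at 16.

**Further compounds**

F1 | step 15 | tert-butyldimethylsilyl dienol ether of 18 (2-silyloxy cyclopenta-1,3-diene: C6=C15(OTBS)–C14=C13, 7β-H) | CC(C)(C)[Si](C)(C)OC1=C[C@H]2[C@H]3[C@](C)(CCC2=C1)[C@@H](Br)CC[C@@]3(C)O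
F2 | step 15 | Diels–Alder adduct: as 21 but with C14=C15 tert-butyldimethylsilyl enol ether in place of the C15 ketone | C=CCOC(=O)[C@H]1C[C@@H]2[C@H]3[C@H]4[C@](C)(CC[C@@]31C=C2O[Si](C)(C)C(C)(C)C)[C@@H](Br)CC[C@@]4(C)O
F3 | step 17 | N-hydroxyphthalimide ester of 22 | O=C(ON1C(=O)c2ccccc2C1=O)[C@H]1C[C@@H]2[C@H]3[C@H]4[C@](C)(CC[C@@]31CC2=O)[C@@H](Br)CC[C@@]4(C)O
F4 | step 13 | 17,17-dibromide (from hydrazone 14) | C[C@]12CCC3(OCCO3)[C@@H](CC4(C)OCCO4)[C@@H]1[C@](C)(O)CCC2(Br)Br
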